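**Retrosynthetic overview**
1. Numbering used throughout: eight-membered ring C1 (carries the side chain, C1′ = side-chain stereocentre) – C2 (C–OH) – C3 (CH2) – C4 (CH–CH3) – C5 – C6 (the two cyclopropane CH, C9 = cyclopropane CH2) – C7=C8 (butenolide; lactone C=O on C7, OCH2 on C8).
2. Target 33 ⇐ ketone 31 (C2=O, vinyl end group) by catalyst-controlled ketone reduction and a final cross-metathesis.
3. 31 ⇐ cyclobutanol 29 (key step): ionisation at C5 of a cyclobutane (ring C5–C4–C6–C9) contracts it to the cyclopropane (new C5–C6 bond) and the C4 cation is captured by the C3 enol carbon (new C3–C4 bond), so the three- and eight-membered rings form together. Enabling feature: C4, the CH(CH3) ring carbon, is a cyclopropylcarbinyl position on the C5–C6–C9 ring and is 1,3-related to the C2 oxygen, i.e. a 1-cyclopropylethyl cation (equivalent to a 2-methylcyclobutyl cation) next to an enolisable C2 ketone.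
4. 29 ⇐ aldehyde 13 + cyclobutylacetate 20: aldol, oxidation, (Z)-enol triflate, Stille hydroxymethylation with lactonisation (butenolide ring), then alkyne to enol acetate.
5. 13 ⇐ enamine-catalysed Michael addition (sets C1′ and C1), Nef/lactol, alkyne homologation; 20 ⇐ ketene [2+2], desymmetrising enolisation (sets C6), methylation (C4), reduction (C5). Ring order: cyclobutane (temporary), butenolide, then cyclopropane and cyclooctane in one operation.

Key step: step 21

Assumption: the (S,S)-lithium amide of step 11 is taken to remove the proton that leads to the (S)-enol ether 17 as drawn; if the opposite sense is found, the (R,R)-amide is used and nothing else changes.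

**Route**

Step 1
Reactants: 1 2-[(tert-butyldimethylsilyl)oxy]acetaldehyde
Product: 4 tert-butyldimethyl{[(2E)-3-nitroprop-2-en-1-yl]oxy}silane, via nitro alcohol 2 (not isolated), via mesylate 3 (not isolated)
Conditions: CH3NO2, NaOH (10 mol %), MeOH, 0 °C; then MsCl, Et3N, CH2Cl2, −10 to 0 °C
Reagents that add atoms: nitromethane C[N+](=O)[O-]
Why: Henry addition followed by mesylation and E1cB loss of methanesulfonate is the standard route to aliphatic nitroalkenes and gives the thermodynamic E isomer; no stereocentre remains.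

Step 2
Reactants: 4 tert-butyldimethyl{[(2E)-3-nitroprop-2-en-1-yl]oxy}silane, 5 hex-5-enal
Product: 6 (2S,3S)-2-(but-3-en-1-yl)-3-{[(tert-butyldimethylsilyl)oxy]methyl}-4-nitrobutanal
Conditions: (R)-α,α-diphenylprolinol trimethylsilyl ether (10 mol %), 4-nitrophenol (20 mol %), toluene, 0 to 20 °C
Reagents that add atoms: none
Why: Enamine-catalysed Michael addition of a linear aldehyde to a nitroalkene (diarylprolinol silyl ether catalysis) should give the syn γ-nitro aldehyde, the anti-enamine being shielded on one face by the diphenyl(silyloxy)methyl group, so that C1′ and C1 are both set by the catalyst, whose (R) enantiomer is chosen for the (2S,3S) product.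

Step 3
Reactants: 6 (2S,3S)-2-(but-3-en-1-yl)-3-{[(tert-butyldimethylsilyl)oxy]methyl}-4-nitrobutanal
Product: 7 (2S,3S)-2-(but-3-en-1-yl)-3-{[(tert-butyldimethylsilyl)oxy]methyl}-4-nitrobutan-1-ol
Conditions: NaBH4, MeOH, 0 °C
Reagents that add atoms: none
Why: Chemoselective borohydride reduction of the aldehyde beside the nitro group, carried out at once so that the α-stereocentre C1′ cannot epimerise.

Step 4
Reactants: 7 (2S,3S)-2-(but-3-en-1-yl)-3-{[(tert-butyldimethylsilyl)oxy]methyl}-4-nitrobutan-1-ol
Product: 9 (3R,4S)-4-(but-3-en-1-yl)-3-{[(tert-butyldimethylsilyl)oxy]methyl}oxolan-2-ol (anomer mixture), via sodium nitronate 8 (not isolated)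
Conditions: NaOMe, MeOH, 0 °C; then aqueous TiCl3, NH4OAc buffer (pH 5–6), THF, 20 °C
Reagents that add atoms: water O
Why: Reductive Nef reaction of the primary nitronate (TiCl3 reduces it to the imine, which hydrolyses); the aldehyde formed at C2 should be trapped at once as the five-membered lactol by the C1′ hydroxymethyl group, which protects it from self-condensation and from epimerisation at C1.

Step 5
Reactants: 9 (3R,4S)-4-(but-3-en-1-yl)-3-{[(tert-butyldimethylsilyl)oxy]methyl}oxolan-2-ol
Product: 10 (2S,3S)-2-(but-3-en-1-yl)-3-{[(tert-butyldimethylsilyl)oxy]methyl}pent-4-yn-1-ol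
Conditions: dimethyl (1-diazo-2-oxopropyl)phosphonate, K2CO3, MeOH, 0 to 20 °C
Reagents that add atoms: dimethyl (1-diazo-2-oxopropyl)phosphonate COP(=O)(OC)C(=[N+]=[N-])C(C)=O
Why: Seyferth–Gilbert homologation in the Ohira–Bestmann variant on the open hydroxy aldehyde form of the lactol, a standard lactol-to-alkynol conversion; the new alkyne carbon is the future C3 and the mild carbonate conditions should leave C1 untouched.

Step 6
Reactants: 10 (2S,3S)-2-(but-3-en-1-yl)-3-{[(tert-butyldimethylsilyl)oxy]methyl}pent-4-yn-1-ol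
Product: 11 (2S,3S)-2-(but-3-en-1-yl)-3-{[(tert-butyldimethylsilyl)oxy]methyl}pent-4-yn-1-yl acetate
Conditions: Ac2O, pyridine, DMAP (5 mol %), CH2Cl2, 0 °C
Reagents that add atoms: acetic anhydride CC(=O)OC(C)=O
Why: Acetylation of the only free hydroxyl installs the acetate of the target early, while the other primary oxygen is still silylated.

Step 7
Reactants: 11 (2S,3S)-2-(but-3-en-1-yl)-3-{[(tert-butyldimethylsilyl)oxy]methyl}pent-4-yn-1-yl acetate
Product: 12 (2S,3S)-2-(but-3-en-1-yl)-3-(hydroxymethyl)pent-4-yn-1-yl acetate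
Conditions: HF·pyridine, THF, 0 to 20 °C
Reagents that add atoms: none
Why: Fluoride-mediated cleavage of the primary silyl ether under buffered conditions that leave the acetate and the terminal alkyne intact; the 1,4-related acetate should not migrate.

Step 8
Reactants: 12 (2S,3S)-2-(but-3-en-1-yl)-3-(hydroxymethyl)pent-4-yn-1-yl acetate
Product: 13 (2S,3S)-2-(but-3-en-1-yl)-3-formylpent-4-yn-1-yl acetate
Conditions: Dess–Martin periodinane, NaHCO3, CH2Cl2, 0 °C
Reagents that add atoms: none
Why: Dess–Martin oxidation under buffered, non-basic conditions should give the α-ethynyl aldehyde (C8) without enolisation; it is used crude in step 15 because C1 is now α to a carbonyl group.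

Step 9
Reactants: 14 methyl but-3-enoate
Product: 15 methyl 2-(2,2-dichloro-3-oxocyclobutyl)acetate (racemic)
Conditions: Cl3CCOCl, Zn–Cu couple, Et2O/DME, sonication, 20 °C
Reagents that add atoms: trichloroacetyl chloride ClC(=O)C(Cl)(Cl)Cl
Why: [2+2] cycloaddition of dichloroketene (made in the flask by zinc dechlorination) to a monosubstituted alkene; the carbonyl carbon bonds to the terminal CH2, which gives the 3-substituted 2,2-dichlorocyclobutanone as a racemate.

Step 10
Reactants: 15 methyl 2-(2,2-dichloro-3-oxocyclobutyl)acetate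
Product: 16 methyl 2-(3-oxocyclobutyl)acetate
Conditions: Zn dust, AcOH, 20 to 50 °C
Reagents that add atoms: none
Why: Reductive dechlorination of the α,α-dichloro ketone with zinc in acetic acid removes the only stereocentre and gives the achiral 3-substituted cyclobutanone.

Step 11
Reactants: 16 methyl 2-(3-oxocyclobutyl)acetate
Product: 17 methyl 2-[(1S)-3-(trimethylsilyloxy)cyclobut-2-en-1-yl]acetate
Conditions: LiN[(S)-CHMePh]2, Me3SiCl (in situ quench), THF, −100 °C
Reagents that add atoms: chlorotrimethylsilane C[Si](C)(C)Cl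
Why: Enantiotopos-selective deprotonation of a prochiral 3-substituted cyclobutanone by a chiral lithium amide with internal silyl quench (asymmetric desymmetrisation); the choice between the two enantiotopic α-CH2 groups makes C6 a stereocentre, and the ketone is far more acidic than the ester.

Step 12
Reactants: 17 methyl 2-[(1S)-3-(trimethylsilyloxy)cyclobut-2-en-1-yl]acetate
Product: 18 methyl 2-[(1S,2S)-2-methyl-3-oxocyclobutyl]acetate
Conditions: MeI, benzyltrimethylammonium fluoride, 4 Å molecular sieves, THF, −20 to 20 °C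
Reagents that add atoms: iodomethane CI
Why: Fluoride-induced regiospecific alkylation of the silyl enol ether at the carbon that carried the double bond; methyl iodide should approach anti to the adjacent C6 substituent, setting C4 trans to it, and the trans ketone is also the thermodynamic epimer.

Step 13
Reactants: 18 methyl 2-[(1S,2S)-2-methyl-3-oxocyclobutyl]acetate
Product: 19 methyl 2-[(1S,2S,3S)-3-hydroxy-2-methylcyclobutyl]acetate
Conditions: NaBH4, MeOH, −78 °C
Reagents that add atoms: none
Why: Hydride reduction of a 3-substituted cyclobutanone, in which torsional control directs attack anti to the C6 substituent; this should give the all-pseudo-equatorial alcohol, with the C5 hydroxyl cis to the C6 side arm and trans to the C4 methyl group.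

Step 14
Reactants: 19 methyl 2-[(1S,2S,3S)-3-hydroxy-2-methylcyclobutyl]acetate
Product: 20 methyl 2-[(1S,2S,3S)-3-{[tert-butyl(dimethyl)silyl]oxy}-2-methylcyclobutyl]acetate
Conditions: TBSCl, imidazole, DMF, 20 °C
Reagents that add atoms: tert-butyldimethylsilyl chloride CC(C)(C)[Si](C)(C)Cl
Why: Standard silylation protects the cyclobutanol through the enolate, oxidation and triflation steps.

Step 15
Reactants: 20 methyl 2-[(1S,2S,3S)-3-{[tert-butyl(dimethyl)silyl]oxy}-2-methylcyclobutyl]acetate, 13 (2S,3S)-2-(but-3-en-1-yl)-3-formylpent-4-yn-1-yl acetate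
Product: 22 methyl (4S,5S)-5-(acetoxymethyl)-2-[(1R,2S,3S)-3-{[tert-butyl(dimethyl)silyl]oxy}-2-methylcyclobutyl]-4-ethynyl-3-hydroxynon-8-enoate (mixture at C2 and C3 of the chain), via lithium enolate 21 (not isolated)
Conditions: LiN(iPr)2, THF, −78 °C; then 13, −78 °C; AcOH quench
Reagents that add atoms: none
Why: Aldol addition of a lithium ester enolate to an aldehyde joins the fragments at the future C7–C8 bond; the two new stereocentres are left as a mixture because both are erased in steps 16 to 18, addition at −78 °C should outrun enolisation of the α-branched aldehyde, and any minor diastereomer from incomplete enantiopurity of a fragment is separated later.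

Step 16
Reactants: 22 β-hydroxy ester
Product: 23 methyl (4S,5S)-5-(acetoxymethyl)-2-[(1R,2S,3S)-3-{[tert-butyl(dimethyl)silyl]oxy}-2-methylcyclobutyl]-4-ethynyl-3-oxonon-8-enoate
Conditions: Dess–Martin periodinane, NaHCO3, CH2Cl2, 0 to 20 °C
Reagents that add atoms: none
Why: Dess–Martin oxidation of the β-hydroxy ester to the β-keto ester, whose acidic C7–H from now on shields the less acidic C1–H from base.

Step 17
Reactants: 23 β-keto ester
Product: 25 methyl (2Z,4S,5S)-5-(acetoxymethyl)-2-[(1R,2S,3S)-3-{[tert-butyl(dimethyl)silyl]oxy}-2-methylcyclobutyl]-4-ethynyl-3-{[(trifluoromethyl)sulfonyl]oxy}nona-2,8-dienoate, via sodium enolate 24 (not isolated)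
Conditions: NaH, THF, 0 °C; then PhNTf2, 0 to 20 °C
Reagents that add atoms: N-phenylbis(trifluoromethanesulfonimide) FC(F)(F)S(=O)(=O)N(c1ccccc1)S(=O)(=O)C(F)(F)F
Why: O-Triflation of the sodium-chelated β-keto ester enolate should give the enol triflate with the triflate cis to the ester (Z), the geometry needed for lactonisation; one equivalent of base removes only the doubly activated C7–H.

Step 18
Reactants: 25 (Z)-enol triflate
Product: 27 (2S,3S)-2-(but-3-en-1-yl)-3-{4-[(1R,2S,3S)-3-{[tert-butyl(dimethyl)silyl]oxy}-2-methylcyclobutyl]-5-oxo-2,5-dihydrofuran-3-yl}pent-4-yn-1-yl acetate, via hydroxymethyl enoate 26 (not isolated)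
Conditions: Bu3SnCH2OH, Pd(PPh3)4 (10 mol %), LiCl, 1,4-dioxane, 100 °C
Reagents that add atoms: (tributylstannyl)methanol CCCC[Sn](CCCC)(CCCC)CO
Why: Stille coupling of the enol triflate with the hydroxymethyl stannane proceeds with retention of alkene geometry, and the resulting (Z)-γ-hydroxy enoate should lactonise under the reaction conditions to the 3,4-disubstituted butenolide.

Step 19
Reactants: 27 silyl-protected butenolide
Product: 28 (2S,3S)-2-(but-3-en-1-yl)-3-{4-[(1R,2S,3S)-3-hydroxy-2-methylcyclobutyl]-5-oxo-2,5-dihydrofuran-3-yl}pent-4-yn-1-yl acetate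
Conditions: HF·pyridine, pyridine, THF, 0 to 20 °C
Reagents that add atoms: none
Why: Buffered fluoride desilylation of the secondary silyl ether avoids base, which would threaten the C1–H (γ to the lactone carbonyl and propargylic) and the acetate.

Step 20
Reactants: 28 alkynyl cyclobutanol
Product: 29 (3R,4S)-4-(acetoxymethyl)-3-{4-[(1R,2S,3S)-3-hydroxy-2-methylcyclobutyl]-5-oxo-2,5-dihydrofuran-3-yl}octa-1,7-dien-2-yl acetate
Conditions: AcOH, [RuCl2(p-cymene)]2 (2 mol %), tri(2-furyl)phosphine (8 mol %), Na2CO3 (5 mol %), toluene, 50 °C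
Reagents that add atoms: acetic acid CC(=O)O
Why: Ruthenium-catalysed Markovnikov addition of a carboxylic acid to a terminal alkyne gives the 1-alken-2-yl acetate, an enol derivative of the C2 ketone whose nucleophilic carbon is fixed at C3 and which leaves the C1 stereocentre untouched.

Step 21
Reactants: 29 enol acetate cyclobutanol
Product: 31 (2S)-2-[(C1R,C4S,C5R,C6R)-tricyclic C2 ketone]hex-5-en-1-yl acetate (cis-fused cyclopropane C5–C6–C9, cyclooctenone C1–C8, butenolide at C7=C8, methyl on C4), via cyclobutyl triflate 30 (not isolated)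
Conditions: Tf2O, 2,6-di-tert-butyl-4-methylpyridine, CH2Cl2 (0.005 M), −78 to −20 °C; aqueous NaHCO3
Reagents that add atoms: none
Why: Proposed new method: the cyclobutanol is triflated in situ and 30 ionises with participation of the antiperiplanar C4–C6 ring bond (the triflate is pseudo-equatorial), so that C6 shifts from C4 to C5 and displaces triflate from the rear, the C5–C6 cyclopropane bond forming by 1,3-closure across the four-membered ring while the charge moves to C4 (bisected 1-cyclopropylethyl cation), which is alkylated by the enol acetate carbon C3 to close the eight-membered ring (C3–C4 bond; both enol carbons and the cationic carbon are ring members), after which the acetoxycarbenium ion gives up its acetyl group to leave the C2 ketone. The closest known reactions are the solvolytic ring contraction of 2-methylcyclobutyl sulfonates to 1-cyclopropylethyl products and the termination of carbocations by enol esters or silyl enol ethers (SN1-type α-alkylation, cation–olefin cyclisation); their combination and the eight-membered closure are new. C6 keeps its configuration (migrating carbon, retention) and C5 is inverted (rear-side bond shift), so the triflate cis to the C6 substituent in 30 translates into the cis-fused cyclopropane; C4 is set because the methyl group trans to the triflate ends up anti to the ring in the cation and because the tether through C7=C8–C1–C2 can only reach the lobe that faced C6. The step needs migration of the methyl-bearing ring bond (the other bond would give a primary cyclopropylcarbinyl cation) and capture at C4 in the eight-membered mode in preference to attack at ring carbon C6 (six-membered ring, homoallyl product), proton loss or intermolecular capture; the methyl-stabilised carbinyl carbon carries most of the charge, C6 is deactivated by the electron-poor butenolide, and the non-nucleophilic medium (hindered base, high dilution) with reversible ion-pair return to a covalent triflate keeps the cation available for the slow ring closure.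

Step 22
Reactants: 31 tricyclic ketone
Product: 32 (2S)-2-[(C1R,C2S,C4S,C5R,C6R)-tricyclic C2 alcohol]hex-5-en-1-yl acetate
Conditions: (R)-1-methyl-3,3-diphenyltetrahydro-1H,3H-pyrrolo[1,2-c][1,3,2]oxazaborole ((R)-Me-CBS, 20 mol %), catecholborane, toluene/CH2Cl2, −78 °C
Reagents that add atoms: none
Why: Corey–Bakshi–Shibata reduction in which the catalyst differentiates the branched C1 side from the C3 methylene side of the ketone, so that the (R)-catalyst should deliver hydride to give the (S)-carbinol at C2; catecholborane at −78 °C leaves the terminal alkene, the butenolide and the acetate alone.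

Step 23
Reactants: 32 tricyclic alcohol
Product: 33 target, (2S)-2-[(C1R,C2S,C4S,C5R,C6R)-tricyclic C2 alcohol]-6-methylhept-5-en-1-yl acetate
Conditions: 2-methylbut-2-ene (excess), second-generation Grubbs catalyst RuCl2(=CHPh)(PCy3)(H2IMes) (5 mol %), CH2Cl2, 40 °C
Reagents that add atoms: 2-methylbut-2-ene CC=C(C)C
Why: Olefin cross-metathesis of a monosubstituted alkene with 2-methylbut-2-ene converts the vinyl terminus into the trisubstituted isopropylidene end group; the tetrasubstituted butenolide alkene is inert and no stereocentre is touched.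

**Compound list**
1 | 2-[(tert-butyldimethylsilyl)oxy]acetaldehyde | O=CCO[Si](C)(C)C(C)(C)C | starting material
2 | 1-[(tert-butyldimethylsilyl)oxy]-3-nitropropan-2-ol (racemic, not isolated) | CC(C)(C)[Si](C)(C)OCC(O)C[N+](=O)[O-] | intermediate
3 | 1-[(tert-butyldimethylsilyl)oxy]-3-nitropropan-2-yl methanesulfonate (not isolated) | CC(C)(C)[Si](C)(C)OCC(OS(C)(=O)=O)C[N+](=O)[O-] | intermediate
4 | tert-butyldimethyl{[(2E)-3-nitroprop-2-en-1-yl]oxy}silane | CC(C)(C)[Si](C)(C)OC/C=C/[N+](=O)[O-] | intermediate
5 | hex-5-enal | C=CCCCC=O | starting material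
6 | (2S,3S)-2-(but-3-en-1-yl)-3-{[(tert-butyldimethylsilyl)oxy]methyl}-4-nitrobutanal | O=C[C@@H](CCC=C)[C@@H](C[N+](=O)[O-])CO[Si](C)(C)C(C)(C)C | intermediate
7 | (2S,3S)-2-(but-3-en-1-yl)-3-{[(tert-butyldimethylsilyl)oxy]methyl}-4-nitrobutan-1-ol | OC[C@@H](CCC=C)[C@@H](C[N+](=O)[O-])CO[Si](C)(C)C(C)(C)C | intermediate
8 | sodium nitronate of 7 (not isolated) | [Na+].OC[C@@H](CCC=C)[C@@H](C=[N+]([O-])[O-])CO[Si](C)(C)C(C)(C)C | intermediate
9 | (3R,4S)-4-(but-3-en-1-yl)-3-{[(tert-butyldimethylsilyl)oxy]methyl}oxolan-2-ol (anomer mixture) | OC1OC[C@@H](CCC=C)[C@@H]1CO[Si](C)(C)C(C)(C)C | intermediate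
10 | (2S,3S)-2-(but-3-en-1-yl)-3-{[(tert-butyldimethylsilyl)oxy]methyl}pent-4-yn-1-ol | OC[C@@H](CCC=C)[C@@H](C#C)CO[Si](C)(C)C(C)(C)C | intermediate
11 | (2S,3S)-2-(but-3-en-1-yl)-3-{[(tert-butyldimethylsilyl)oxy]methyl}pent-4-yn-1-yl acetate | CC(=O)OC[C@@H](CCC=C)[C@@H](C#C)CO[Si](C)(C)C(C)(C)C | intermediate
12 | (2S,3S)-2-(but-3-en-1-yl)-3-(hydroxymethyl)pent-4-yn-1-yl acetate | CC(=O)OC[C@@H](CCC=C)[C@@H](C#C)CO | intermediate
13 | (2S,3S)-2-(but-3-en-1-yl)-3-formylpent-4-yn-1-yl acetate | CC(=O)OC[C@@H](CCC=C)[C@@H](C#C)C=O | intermediate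
14 | methyl but-3-enoate | C=CCC(=O)OC | starting material
15 | methyl 2-(2,2-dichloro-3-oxocyclobutyl)acetate (racemic) | COC(=O)CC1CC(=O)C1(Cl)Cl | intermediate
16 | methyl 2-(3-oxocyclobutyl)acetate | COC(=O)CC1CC(=O)C1 | intermediate
17 | methyl 2-[(1S)-3-(trimethylsilyloxy)cyclobut-2-en-1-yl]acetate | COC(=O)C[C@@H]1CC(O[Si](C)(C)C)=C1 | intermediate
18 | methyl 2-[(1S,2S)-2-methyl-3-oxocyclobutyl]acetate | COC(=O)C[C@@H]1CC(=O)[C@H]1C | intermediate
19 | methyl 2-[(1S,2S,3S)-3-hydroxy-2-methylcyclobutyl]acetate | COC(=O)C[C@@H]1C[C@H](O)[C@H]1C | intermediate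
20 | methyl 2-[(1S,2S,3S)-3-{[tert-butyl(dimethyl)silyl]oxy}-2-methylcyclobutyl]acetate | COC(=O)C[C@@H]1C[C@H](O[Si](C)(C)C(C)(C)C)[C@H]1C | intermediate
21 | lithium enolate of 20 (not isolated) | [Li]OC(OC)=C[C@@H]1C[C@H](O[Si](C)(C)C(C)(C)C)[C@H]1C | intermediate
22 | methyl (4S,5S)-5-(acetoxymethyl)-2-[(1R,2S,3S)-3-{[tert-butyl(dimethyl)silyl]oxy}-2-methylcyclobutyl]-4-ethynyl-3-hydroxynon-8-enoate (mixture at C2 and C3) | CC(=O)OC[C@@H](CCC=C)[C@@H](C#C)C(O)C(C(=O)OC)[C@@H]1C[C@H](O[Si](C)(C)C(C)(C)C)[C@H]1C | intermediate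
23 | methyl (4S,5S)-5-(acetoxymethyl)-2-[(1R,2S,3S)-3-{[tert-butyl(dimethyl)silyl]oxy}-2-methylcyclobutyl]-4-ethynyl-3-oxonon-8-enoate | CC(=O)OC[C@@H](CCC=C)[C@@H](C#C)C(=O)C(C(=O)OC)[C@@H]1C[C@H](O[Si](C)(C)C(C)(C)C)[C@H]1C | intermediate
24 | sodium (Z)-enolate of 23 (not isolated) | [Na+].CC(=O)OC[C@@H](CCC=C)[C@@H](C#C)/C([O-])=C(/C(=O)OC)[C@@H]1C[C@H](O[Si](C)(C)C(C)(C)C)[C@H]1C | intermediate
25 | methyl (2Z,4S,5S)-5-(acetoxymethyl)-2-[(1R,2S,3S)-3-{[tert-butyl(dimethyl)silyl]oxy}-2-methylcyclobutyl]-4-ethynyl-3-{[(trifluoromethyl)sulfonyl]oxy}nona-2,8-dienoate | CC(=O)OC[C@@H](CCC=C)[C@@H](C#C)/C(OS(=O)(=O)C(F)(F)F)=C(/C(=O)OC)[C@@H]1C[C@H](O[Si](C)(C)C(C)(C)C)[C@H]1C | intermediate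
26 | methyl (2Z,4S,5S)-5-(acetoxymethyl)-2-[(1R,2S,3S)-3-{[tert-butyl(dimethyl)silyl]oxy}-2-methylcyclobutyl]-4-ethynyl-3-(hydroxymethyl)nona-2,8-dienoate (not isolated) | CC(=O)OC[C@@H](CCC=C)[C@@H](C#C)/C(CO)=C(/C(=O)OC)[C@@H]1C[C@H](O[Si](C)(C)C(C)(C)C)[C@H]1C | intermediate
27 | (2S,3S)-2-(but-3-en-1-yl)-3-{4-[(1R,2S,3S)-3-{[tert-butyl(dimethyl)silyl]oxy}-2-methylcyclobutyl]-5-oxo-2,5-dihydrofuran-3-yl}pent-4-yn-1-yl acetate | CC(=O)OC[C@@H](CCC=C)[C@@H](C#C)C1=C(C(=O)OC1)[C@@H]2C[C@H](O[Si](C)(C)C(C)(C)C)[C@H]2C | intermediate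
28 | (2S,3S)-2-(but-3-en-1-yl)-3-{4-[(1R,2S,3S)-3-hydroxy-2-methylcyclobutyl]-5-oxo-2,5-dihydrofuran-3-yl}pent-4-yn-1-yl acetate | CC(=O)OC[C@@H](CCC=C)[C@@H](C#C)C1=C(C(=O)OC1)[C@@H]2C[C@H](O)[C@H]2C | intermediate
29 | (3R,4S)-4-(acetoxymethyl)-3-{4-[(1R,2S,3S)-3-hydroxy-2-methylcyclobutyl]-5-oxo-2,5-dihydrofuran-3-yl}octa-1,7-dien-2-yl acetate | CC(=O)OC[C@@H](CCC=C)[C@@H](C(=C)OC(C)=O)C1=C(C(=O)OC1)[C@@H]2C[C@H](O)[C@H]2C | intermediate
30 | cyclobutyl trifluoromethanesulfonate of 29 (not isolated) | CC(=O)OC[C@@H](CCC=C)[C@@H](C(=C)OC(C)=O)C1=C(C(=O)OC1)[C@@H]2C[C@H](OS(=O)(=O)C(F)(F)F)[C@H]2C | intermediate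
31 | (2S)-2-[(C1R,C4S,C5R,C6R)-tricyclic C2 ketone]hex-5-en-1-yl acetate: cis-fused cyclopropane (C5, C6, C9), cyclooctenone (C1–C8, C2=O, CH3 on C4) and butenolide (C7=C8, lactone C=O on C7) | CC(=O)OC[C@@H](CCC=C)[C@@H]1C2=C(C(=O)OC2)[C@@H]2C[C@@H]2[C@@H](C)CC1=O | intermediate
32 | (2S)-2-[(C1R,C2S,C4S,C5R,C6R)-tricyclic C2 alcohol]hex-5-en-1-yl acetate (same tricycle with C2–OH) | CC(=O)OC[C@@H](CCC=C)[C@@H]1C2=C(C(=O)OC2)[C@@H]2C[C@@H]2[C@@H](C)C[C@@H]1O | intermediate
33 | target: (2S)-2-[(C1R,C2S,C4S,C5R,C6R)-tricyclic C2 alcohol]-6-methylhept-5-en-1-yl acetate | CC(=O)OC[C@@H](CCC=C(C)C)[C@@H]1C2=C(C(=O)OC2)[C@@H]2C[C@@H]2[C@@H](C)C[C@@H]1O | target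

**Totals**
Total step count: 23. Longest linear sequence: 17 steps (steps 1 to 8, then 15 to 23); the cyclobutane branch is steps 9 to 14.

**Steps most likely to fail**

Step 21 (proposed new method). The cation may be lost before the eight-membered ring closes: proton loss from the methyl group, attack of the enol carbon at ring carbon C6 (six-membered ring), or intermolecular capture.

Step 18. Transmetalation at the hindered, tetrasubstituted enol triflate may be slow, so that triflate hydrolysis and loss of the stannane compete. The fallback sets out from enol triflate 25 and returns at butenolide 27. Palladium-catalysed reductive carbonylation (CO, Bu3SnH, Pd(PPh3)4, THF, 50 °C) gives the formyl ester F1, in which carbon monoxide insertion replaces the slow transfer of the hydroxymethyl group. Reduction with NaBH4 and CeCl3 at −78 °C gives allylic alcohol 26, which lactonises to 27.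

Step 13. Facial selectivity of hydride delivery may be poor or reversed, because attack anti to the C6 substituent is syn to the adjacent C4 methyl group. The fallback sets out from ketone 18 and returns at alcohol 19. LiBH(sBu)3 at −78 °C, which attacks anti to the methyl group, gives the C5-epimeric alcohol F2. Mitsunobu inversion with 4-nitrobenzoic acid (PPh3, diisopropyl azodicarboxylate) gives the 4-nitrobenzoate F3, and K2CO3 in methanol gives 19.

Further compounds
F1 | step 18 | methyl (2Z,4S,5S)-5-(acetoxymethyl)-2-[(1R,2S,3S)-3-{[tert-butyl(dimethyl)silyl]oxy}-2-methylcyclobutyl]-4-ethynyl-3-formylnona-2,8-dienoate | CC(=O)OC[C@@H](CCC=C)[C@@H](C#C)/C(C=O)=C(/C(=O)OC)[C@@H]1C[C@H](O[Si](C)(C)C(C)(C)C)[C@H]1C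
F2 | step 13 | methyl 2-[(1S,2S,3R)-3-hydroxy-2-methylcyclobutyl]acetate | COC(=O)C[C@@H]1C[C@@H](O)[C@H]1C
F3 | step 13 | (1S,2S,3S)-3-(2-methoxy-2-oxoethyl)-2-methylcyclobutyl 4-nitrobenzoate | COC(=O)C[C@@H]1C[C@H](OC(=O)c2ccc(cc2)[N+](=O)[O-])[C@H]1C
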